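All runs stem from a simulated flask with constants of no real substance; noise was put on by code.

The charge of coupling partner in this flask stays a fixed sum: what is left, plus what has gone to products, spent catalyst and decomposed reagent. So I ask how far the left-handed substrate gets before that charge has gone elsewhere.

in all of them: left-handed substrate 0.50 M; right-handed substrate 0.50 M

|  | coupling partner | free catalyst | remark |
|---|---|---|---|
| ash | 0.75 equiv | 5 mol% | run made earlier |
| cedar | 3 equiv | 5 mol% | run made earlier |
| elm | 1.5 equiv | 7.5 mol% | run made earlier |
| flask | 1.50 equiv | 5 mol% |  |

| run | time / h | left-handed product / % |
|---|---|---|
| ash | 1.00 | 6.2 |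
| ash | 2.00 | 9.8 |
| ash | 3.00 | 13.6 |
| ash | 6.00 | 14.8 |
| ash | 12.0 | 13.0 |
| cedar | 2.50 | 32.3 |
| cedar | 5.00 | 35.2 |
| cedar | 8.00 | 34.9 |
| cedar | 10.0 | 33.8 |
| cedar | 12.0 | 33.8 |
| elm | 1.00 | 18.7 |
| elm | 2.00 | 25.3 |
| elm | 3.00 | 26.0 |
| elm | 6.00 | 29.2 |
| elm | 12.0 | 26.7 |

(readings scatter by 1 percentage point)

- free catalyst is single-handed; left-handed substrate and right-handed substrate are mirror images of each other, charged as a racemate, each of them at the stated concentration
- reactions considered so far: coupling partner + free catalyst + left-handed substrate -> free catalyst + left-handed product; coupling partner + free catalyst + right-handed substrate -> free catalyst + right-handed product; coupling partner + free catalyst -> spent catalyst; coupling partner -> decomposed reagent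

I work in logarithms. Taking the mean of the last two readings, the logarithm of left-handed substrate charged over left-handed substrate left reads 0.326 in ash, 0.819 in elm and 1.13 in cedar. This logarithm should grow with partner times catalyst. Divided by equivalents times loading, the readings give 8.69, 7.28 and 7.51. Their mean, scaled to the flask, gives a final exposure of 0.587, exposure being that logarithm.

Now the ladder. On the fastest rung stands the partner: elm has 0.468 of its exposure after 1.00 h, so the exposure to come shrinks with a life of 1.18 h. Next, the flask's left-handed substrate needs 2.01 h per unit of exposure at its starting pace, which is longer, so I expect the exposure in the flask to level off below one unit. Slowest is the 12.0 h span of the runs, whose late readings no longer rise.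

At fixed exposure the partner lost is fixed, so extra charge stays in what is left, and the order is charge over left. The share left is the exposure to come over the final exposure. Counting the whole 20% as left-handed product, that share is 0.130, an order of 7.69. Right-handed product, unmeasured, lowers this, so I commit to an order above one and below that.

- apparent order in coupling partner when 20% of the left-handed substrate and right-handed substrate together are converted (percent change of the rate of making left-handed product for one percent more coupling partner charged)
- factor on the rate of making left-handed product when 20% of the left-handed substrate and right-handed substrate together are converted if free catalyst is charged twice over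

The forecast gives 3.5 (2 to 7) and 4.2 (2.8 to 7.5), reasoning that “the extra partner charged survives entirely”. The flask gives an order of 3.3 and a factor of 3.65.

    coupling partner + free catalyst + left-handed substrate → free catalyst + left-handed product (k = 32.8 M⁻² h⁻¹)
    coupling partner + free catalyst + right-handed substrate → free catalyst + right-handed product (k = 4.37 M⁻² h⁻¹)
    coupling partner + free catalyst → spent catalyst (k = 0.224 M⁻¹ h⁻¹)
    coupling partner → decomposed reagent (k = 0.579 h⁻¹)

The flask ends with 54% of its left-handed substrate left, a final exposure of 0.616. At 2.00 h the exposure to come is a share of 0.169, and the coupling partner stands at 16.5% of its charge. Taking the reaction of coupling partner to decomposed reagent out of this flask lowers the order from 3.3 to 1.4.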